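## Structural features

The target is a biflavonoid: two 4H-chromen-4-one units held together by one anisole ring. Unit 1 is a 5-hydroxy-7-methoxychromone (benzo ring A fused to pyranone ring C) with a 4-hydroxyphenyl group (ring B) on C2 and the anisole ring E on C3. Ring E is bonded to C3 through the carbon ortho to its methoxy group and, para to that methoxy group, carries C2 of unit 2, a 5,7-dihydroxychromone (pyranone ring F fused to benzo ring D). The target has no stereocentre; the only adjacent stereocentres in the plan are the transient C2/C3 pair of the chromanone stage, which are erased again. The fragile elements are the four phenols, the base-sensitive pyranone rings, and the need to tell six oxygens apart (methyl on O7 of unit 1 and on ring E; hydrogen on O5 of unit 1, on ring B and on O5/O7 of unit 2). The real difficulty is the fully substituted C2=C3 bond of ring C, with rings B and E side by side next to the 5,7-dioxygenated ring A, where a late aryl–aryl coupling at C3 would be severely hindered. The key step exploits the contiguous pattern on ring A: O1 on C8a, the C4 carbonyl on the neighbouring C4a, and an oxygen on C5 beside C4a. This is the imprint of a carboxylic acid inserted across a 3,5-dimethoxybenzyne, with the methoxy group next to the triple bond fixing the orientation. The peri position of that same methoxy group later allows its selective removal by chelation.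

## Logic of the disconnections

20 to 19. Cut: three O–benzyl bonds (ring B oxygen, O5 and O7 of unit 2), and a methyl group is put back on O5 of unit 1. Reason: all phenols stay masked during enolate and acyl-transfer chemistry, and a methyl on O5 is what a symmetric dimethoxy aryne leaves there. Gain: ring A never needs stepwise differentiation of its oxygens. Demand: one Lewis acid must remove benzyl groups and only the methyl ether peri to the C4 carbonyl, sparing O7–CH3 and the ring E methyl ether.

19 to 17 (through 18). Cut: O1–C2 and C2–C3 of ring F. Reason: a 2-aroyloxyacetophenone is the classical open form of a flavone. Gain: unit 2 becomes an ester of two simple pieces. Demand: a base that forms the methyl ketone enolate without adding to the pyranone of unit 1, then acid-induced ring closure that leaves the benzyl ethers in place.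

17 to 14 and 16; 16 to 15; 14 to 13. Cut: the aryl ester C–O bond, the two O–benzyl bonds of 16 and the O–CH3 bond of the ring E ester. Reason: these are the only heteroatom links between the halves. Gain: a convergent union of 14 with a two-fold protected form of 15. Demand: acylation of a hydrogen-bonded, hindered phenol; benzylation of 15 that stops at the chelated hydroxyl; ester hydrolysis that does not open ring C.

13 to 12. Cut: none in the skeleton; the C2=C3 double bond is taken back to two sp3 centres. Reason: the saturated ring is what an oxa-Michael closure delivers. Gain: access to the key-step product. Demand: a dehydrogenation that tolerates benzyl and methyl ethers; the configuration of 12 is irrelevant.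

12 to 5 and 9 (through 10 and 11). Cut: O1–C8a, C4–C4a and O1–C2. Reason: these three bonds are exactly those made when 10 inserts into the carboxyl C–O bond of 9 and the freed phenoxide 11 adds to its enone. Gain: ring A comes from a symmetric aromatic, and rings B and E arrive already joined to C2 and C3. Demand: attack of the carboxylate at the aryne carbon remote from the flanking methoxy group, acyl transfer faster than protonation, and 6-endo ring closure.

Design of the 5/9 pair. The skeletons and protecting groups of 5 and 9 are kept as they stand, for these reasons: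
- The ring E carboxyl stays a methyl ester, so 9 has a single acidic site and the future C2 of unit 2 is already in place.
- Ring B stays benzylated, so the last step removes it together with the other benzyl groups.
- The 3,5-dimethoxy pattern is kept symmetric, so no regiochemical question arises when 5 is made.
- The one adjustment is operational: 5 is the limiting partner, to suppress a second arylation at the acidic C3–H of 12.

9 to 7 and 8; 7 to 6. Cut: the Cα=Cβ double bond, then the aryl–carboxyl C–C bond on ring E. Reason: a 2,3-diarylacrylic acid is the Perkin product of an arylacetic acid and an aldehyde, and the ring E ester carbon can be brought in as CO. Gain: two commercial aromatics. Demand: E-selective condensation; carbonylation in the presence of a free acid.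

5 to 2 to 1 (through 3 and 4). Cut: C–Si and O–S bonds of 5, then the C–Br bond of 2. Reason: an ortho-silylaryl triflate is the standard latent aryne and the silyl group can be moved from oxygen to the brominated carbon. Gain: symmetric 1, whose two ortho positions are equivalent. Demand: bromination ortho rather than para to the hydroxyl.

## Other disconnections considered

Alternative 1: The cut removes the C2–C3 and O1–C2 bonds of both pyranones (rings C and F) together and leads back to the bis(aryl ester) A1. In A1, ring A is a 2-aroyloxy deoxybenzoin and ring E carries the ester of a 2-acetylphenol. Forward, excess LiN(SiMe3)2 would form the benzylic enolate and the methyl ketone enolate. Each would take the aroyl group from its neighbouring phenol oxygen (two Baker–Venkataraman shifts), and acid would then close both rings to the tetra-O-benzyl ether A2; hydrogenolysis would finish.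
- In favour: only classical enolate chemistry; both heterocycles are formed in one operation.
- Better than the chosen plan: A2 has benzyl on O5 of unit 1, so the endgame is a plain hydrogenolysis with no selective demethylation. The precedent for each half-reaction is also firmer than for an aryne insertion with an α-aryl acid.
- Against it here: ring A of A1 needs three different oxygen substituents (aroyl, benzyl, methyl), hence stepwise differentiation of a phloroglucinol-type deoxybenzoin. Two different aroyl groups must be placed on two different phenols. In the double rearrangement two enolates and several carbonyl electrophiles coexist, so crossed acyl transfer and slow reaction of the hindered benzylic enolate are concerns.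
- Comparison: structurally the chosen plan gets ring A from symmetric 1 and fixes regiochemistry through the aryne. Mechanistically both are anionic acyl transfers to carbon. Step economy should be about equal, because the oxygen differentiation costs roughly what the aryne precursor and the Perkin acid cost.

Alternative 2: The cut goes through C3–C4 and O1–C2 of ring C. 2,4,6-Trimethoxybenzoyl chloride A3 and the diarylalkyne A4 would be combined with SnCl4. The acylium carbon would bond to the alkyne carbon bearing ring E, the vinyl cation beside ring B would be captured by an ortho methoxy oxygen, and loss of that methyl group to chloride would give chromone A5.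
- In favour: A4 is two steps away by Sonogashira coupling, and A3 comes from a symmetric ring (equal to the chosen plan).
- Better than the chosen plan: the chromone arrives at the correct oxidation level, so no dehydrogenation step is needed.
- Against it here: regiocontrol rests on the polarisation of the alkyne. Ring E therefore has to be electron-poor and free of an ortho methoxy nucleophile, so it carries a tosylate that must later be removed and replaced by methyl (two extra steps on a chromone). A strong Lewis acid, possible chloride capture of the vinyl cation, and the hindered acylium are further concerns.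
- Comparison: both plans use an electronic bias for regiochemistry. In the chosen plan the bias is built into ring A and is independent of the other rings; here it depends on the protecting-group pattern. Step economy is similar or slightly worse because of the tosylate exchange, and the ester-to-flavone endgame is the same.

Alternative 3: The cut removes two bonds of ring E itself. The 3-(methoxyethynyl)flavone A6 and methyl coumalate A7 would combine on heating by a (4+2) cycloaddition followed by decarboxylative aromatisation. This would give A8, the 5-O-benzyl analogue of 13.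
- In favour: ring E is built with its 1,2,4-pattern fixed by the polarity match of ynol ether and pyrone. The conditions are neutral and metal-free. The crowded C3–aryl bond is never made by coupling, which is equal to the chosen plan, where it comes from the Perkin acid.
- Better than the chosen plan: A8 has benzyl on O5, so no peri-demethylation is needed.
- Against it here: A6 requires the complete unit 1 flavone with a differentiated ring A, followed by halogenation at C3 and installation of an acid- and heat-sensitive ynol ether. The cycloaddition has to occur at an alkyne flanked by the C4 carbonyl and ring B.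
- Comparison: the regiocontrol of the pericyclic step is as predictable as that of the aryne addition (equal). The sequence is linear and should be longer before it reaches the stage of 13, so the chosen plan is the more convergent and shorter.

Key step: step 5

Assumption: the target has no stereodescriptor and is treated as achiral, with no isolable atropisomer about the C3–ring E bond; 12 is carried on as whatever trans/cis mixture forms, because both centres are lost in step 6.

## Route

Step 1
Reactants: 1 3,5-dimethoxyphenol
Product: 2 2-bromo-3,5-dimethoxyphenol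
Conditions: NBS (1.0 equiv), CH2Cl2, −78 °C to rt
Reagents that add atoms: N-bromosuccinimide, O=C1CCC(=O)N1Br
Why: Electrophilic aromatic bromination; at low temperature in a non-polar solvent bromine should be delivered ortho to the free hydroxyl, the two ortho positions are equivalent and less hindered than the carbon between the two methoxy groups, and one equivalent limits double bromination.

Step 2
Reactants: 2 2-bromo-3,5-dimethoxyphenol
Product: 5 3,5-dimethoxy-2-(trimethylsilyl)phenyl trifluoromethanesulfonate, via aryl trimethylsilyl ether 3 (not isolated), via lithium 2-silylphenoxide 4 (not isolated)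
Conditions: HMDS, THF, 70 °C, then evaporate; n-BuLi, THF, −100 to −78 °C; Tf2O, −78 °C to rt
Reagents that add atoms: hexamethyldisilazane, C[Si](C)(C)N[Si](C)(C)C; trifluoromethanesulfonic anhydride, O=S(=O)(OS(=O)(=O)C(F)(F)F)C(F)(F)F
Why: O-silylation, bromine–lithium exchange and a 1,3 O-to-C silyl shift (retro-Brook rearrangement) place the silyl group on the carbon that carried bromine; the lithium phenoxide is then triflated, which is the standard sequence to ortho-silylaryl triflates.

Step 3
Reactants: 6 2-(5-bromo-2-methoxyphenyl)acetic acid
Product: 7 2-[2-methoxy-5-(methoxycarbonyl)phenyl]acetic acid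
Conditions: CO (balloon), Pd(OAc)2 (5 mol %), Xantphos (6 mol %), Et3N (3 equiv), MeOH/DMF, 75 °C; then aq. HCl
Reagents that add atoms: carbon monoxide, [C-]#[O+]; methanol, CO
Why: Palladium-catalysed alkoxycarbonylation of an aryl bromide (oxidative addition to zerovalent palladium formed from Pd(OAc)2, CO insertion, methanolysis of the acylpalladium); the acetic acid side chain is present as its triethylammonium carboxylate and is not esterified, so only the new carboxyl carbon becomes the methyl ester.

Step 4
Reactants: 7 2-[2-methoxy-5-(methoxycarbonyl)phenyl]acetic acid, 8 4-(benzyloxy)benzaldehyde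
Product: 9 (E)-3-[4-(benzyloxy)phenyl]-2-[2-methoxy-5-(methoxycarbonyl)phenyl]prop-2-enoic acid
Conditions: Ac2O, Et3N, 120 °C; then H2O, 90 °C; aq. HCl
Reagents that add atoms: none
Why: Perkin condensation (Oglialoro variant): the enolate of the mixed anhydride adds to the aldehyde and acetylation–elimination gives the favoured (E)-2,3-diarylacrylic acid with the two aryl groups cis; methyl ester and benzyl ether are inert to Ac2O/Et3N.

Step 5
Reactants: 5 3,5-dimethoxy-2-(trimethylsilyl)phenyl trifluoromethanesulfonate, 9 (E)-3-[4-(benzyloxy)phenyl]-2-[2-methoxy-5-(methoxycarbonyl)phenyl]prop-2-enoic acid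
Product: 12 methyl 3-[(2S,3R)-2-[4-(benzyloxy)phenyl]-5,7-dimethoxy-4-oxochroman-3-yl]-4-methoxybenzoate (racemic trans isomer; one enantiomer named), via 3,5-dimethoxybenzyne 10 (not isolated), via caesium acylphenoxide 11 (not isolated)
Conditions: 5 (1.0 equiv), 9 (1.2 equiv), CsF (4 equiv), THF, 125 °C, sealed tube
Reagents that add atoms: none
Why: Fluoride attacks silicon of 5 and triflate leaves, releasing aryne 10; the caesium carboxylate of 9 adds through oxygen to the aryne carbon remote from the flanking methoxy group (future C8a), because that methoxy group distorts the triple bond and inductively stabilises the aryl anion developing next to it (future C4a). The aryl anion attacks the ester carbonyl it has just created (transient four-membered alkoxide, a 4-exo-trig addition) and ring opening gives the ortho-acylphenoxide 11, a formal insertion of the aryne into the C–O bond of the acid; carbonyl attack should beat conjugate addition because the aryl ester conformation holds the anion beside the carbonyl carbon. Ring C then closes by a 6-endo-trig oxa-Michael addition of the phenoxide oxygen to the β-carbon of the α-aryl enone (O1–C2), and the enolate is protonated at C3. The closest known reaction type is this same insertion of arynes into carboxylic acids, which turns cinnamic acids into chroman-4-ones; the α-aryl acid is a more hindered member of the same substrate class. Both new stereocentres form under reversible conditions (retro-Michael at C2, enolisation at C3), so thermodynamic control should favour the racemic trans isomer with both aryl groups equatorial; no absolute control is needed because both centres disappear in step 6. The step needs regioselective addition to the aryne, secured by the methoxy group beside the triple bond, and chemoselectivity for one acidic site, secured because 9 holds only ethers and a methyl ester besides the carboxylic acid. Keeping 5 as the limiting component limits a second arylation at the acidic C3–H of 12.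

Step 6
Reactants: 12 methyl 3-[(2S,3R)-2-[4-(benzyloxy)phenyl]-5,7-dimethoxy-4-oxochroman-3-yl]-4-methoxybenzoate (racemic trans)
Product: 13 methyl 3-{2-[4-(benzyloxy)phenyl]-5,7-dimethoxy-4-oxo-4H-chromen-3-yl}-4-methoxybenzoate
Conditions: DDQ (2 equiv), 1,4-dioxane, 100 °C
Reagents that add atoms: none
Why: Quinone dehydrogenation of a chroman-4-one: hydride abstraction from C2, where the cation is stabilised by O1 and the 4-alkoxyphenyl group, followed by loss of the C3 proton gives the aromatic pyranone; any cis/trans mixture converges, and unactivated benzyl ethers should survive.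

Step 7
Reactants: 13 methyl 3-{2-[4-(benzyloxy)phenyl]-5,7-dimethoxy-4-oxo-4H-chromen-3-yl}-4-methoxybenzoate
Product: 14 3-{2-[4-(benzyloxy)phenyl]-5,7-dimethoxy-4-oxo-4H-chromen-3-yl}-4-methoxybenzoic acid
Conditions: LiOH·H2O (3 equiv), THF/MeOH/H2O, 40 °C; then 1 M HCl
Reagents that add atoms: lithium hydroxide, [Li+].[OH-]
Why: Saponification of an aryl methyl ester; C2 of the pyranone is shielded by two aryl groups and deactivated by the electron-rich ring A, and a reversible ring opening by hydroxide would be undone on acidification.

Step 8
Reactants: 15 2,4,6-trihydroxyacetophenone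
Product: 16 1-[2,4-bis(benzyloxy)-6-hydroxyphenyl]ethan-1-one
Conditions: BnBr (2.05 equiv), K2CO3, DMF, 0 °C to rt
Reagents that add atoms: benzyl bromide, BrCc1ccccc1
Why: Williamson etherification; after the first ortho hydroxyl and the para hydroxyl are alkylated, the remaining ortho hydroxyl is locked in a hydrogen bond to the acetyl group and is the least nucleophilic, so two equivalents of BnBr should stop at the dibenzyl ether.

Step 9
Reactants: 14 3-{2-[4-(benzyloxy)phenyl]-5,7-dimethoxy-4-oxo-4H-chromen-3-yl}-4-methoxybenzoic acid, 16 1-[2,4-bis(benzyloxy)-6-hydroxyphenyl]ethan-1-one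
Product: 17 2-acetyl-3,5-bis(benzyloxy)phenyl 3-{2-[4-(benzyloxy)phenyl]-5,7-dimethoxy-4-oxo-4H-chromen-3-yl}-4-methoxybenzoate
Conditions: EDCI·HCl, DMAP, CH2Cl2, rt
Reagents that add atoms: none
Why: Steglich esterification; the acylpyridinium formed with DMAP is reactive enough for the hydrogen-bonded phenol, and no other free OH is present.

Step 10
Reactants: 17 2-acetyl-3,5-bis(benzyloxy)phenyl 3-{2-[4-(benzyloxy)phenyl]-5,7-dimethoxy-4-oxo-4H-chromen-3-yl}-4-methoxybenzoate
Product: 19 5,7-bis(benzyloxy)-2-(3-{2-[4-(benzyloxy)phenyl]-5,7-dimethoxy-4-oxo-4H-chromen-3-yl}-4-methoxyphenyl)-4H-chromen-4-one, via 1,3-diketone 18 (not isolated)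
Conditions: LiN(SiMe3)2 (4 equiv), THF, −78 to 0 °C; then TsOH·H2O (excess), toluene, 80 °C
Reagents that add atoms: none
Why: Baker–Venkataraman rearrangement (the methyl ketone enolate takes the aroyl group from the neighbouring phenol oxygen through a six-membered transition state) followed by acid-catalysed cyclodehydration of the hydroxyaryl 1,3-diketone to ring F; the amide base is non-nucleophilic, so the pyranone of unit 1 is not attacked.

Step 11
Reactants: 19 5,7-bis(benzyloxy)-2-(3-{2-[4-(benzyloxy)phenyl]-5,7-dimethoxy-4-oxo-4H-chromen-3-yl}-4-methoxyphenyl)-4H-chromen-4-one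
Product: 20 5,7-dihydroxy-2-{3-[5-hydroxy-2-(4-hydroxyphenyl)-7-methoxy-4-oxo-4H-chromen-3-yl]-4-methoxyphenyl}-4H-chromen-4-one
Conditions: BCl3 (12 equiv), C6HMe5 (10 equiv), CH2Cl2, −78 to 0 °C; then MeOH, H2O
Reagents that add atoms: none
Why: Lewis-acid ether cleavage: BCl3 removes the three benzyl groups (benzyl cations trapped by pentamethylbenzene) and, through a six-membered chelate with the C4 carbonyl, the peri O5 methyl of ring A only; the non-chelated methyl ethers on C7 and on ring E should not be cleaved by BCl3 at or below 0 °C.

## Compound list

1 | 3,5-dimethoxyphenol | COc1cc(O)cc(OC)c1 | starting material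
2 | 2-bromo-3,5-dimethoxyphenol | COc1cc(O)c(Br)c(OC)c1 | intermediate
3 | (2-bromo-3,5-dimethoxyphenoxy)trimethylsilane | COc1cc(O[Si](C)(C)C)c(Br)c(OC)c1 | intermediate
4 | lithium 3,5-dimethoxy-2-(trimethylsilyl)phenoxide | COc1cc([O-])c([Si](C)(C)C)c(OC)c1.[Li+] | intermediate
5 | 3,5-dimethoxy-2-(trimethylsilyl)phenyl trifluoromethanesulfonate | COc1cc(OC)c([Si](C)(C)C)c(OS(=O)(=O)C(F)(F)F)c1 | intermediate
6 | 2-(5-bromo-2-methoxyphenyl)acetic acid | COc1ccc(Br)cc1CC(=O)O | starting material
7 | 2-[2-methoxy-5-(methoxycarbonyl)phenyl]acetic acid | COC(=O)c1ccc(OC)c(CC(=O)O)c1 | intermediate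
8 | 4-(benzyloxy)benzaldehyde | O=Cc1ccc(OCc2ccccc2)cc1 | starting material
9 | (E)-3-[4-(benzyloxy)phenyl]-2-[2-methoxy-5-(methoxycarbonyl)phenyl]prop-2-enoic acid | OC(=O)/C(c1cc(C(=O)OC)ccc1OC)=C/c1ccc(OCc2ccccc2)cc1 | intermediate
10 | 3,5-dimethoxybenzyne (1,2-didehydro-3,5-dimethoxybenzene) | COC1=CC(OC)=CC#C1 | intermediate
11 | caesium 2-{(E)-3-[4-(benzyloxy)phenyl]-2-[2-methoxy-5-(methoxycarbonyl)phenyl]prop-2-enoyl}-3,5-dimethoxyphenoxide | COc1cc([O-])c(C(=O)/C(c2cc(C(=O)OC)ccc2OC)=C/c2ccc(OCc3ccccc3)cc2)c(OC)c1.[Cs+] | intermediate
12 | methyl 3-[(2S,3R)-2-[4-(benzyloxy)phenyl]-5,7-dimethoxy-4-oxochroman-3-yl]-4-methoxybenzoate, racemic trans isomer (2S,3R enantiomer written) | O=C1c2c(OC)cc(OC)cc2O[C@H](c2ccc(OCc3ccccc3)cc2)[C@H]1c1cc(C(=O)OC)ccc1OC | intermediate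
13 | methyl 3-{2-[4-(benzyloxy)phenyl]-5,7-dimethoxy-4-oxo-4H-chromen-3-yl}-4-methoxybenzoate | COC(=O)c1ccc(OC)c(-c2c(-c3ccc(OCc4ccccc4)cc3)oc3cc(OC)cc(OC)c3c2=O)c1 | intermediate
14 | 3-{2-[4-(benzyloxy)phenyl]-5,7-dimethoxy-4-oxo-4H-chromen-3-yl}-4-methoxybenzoic acid | OC(=O)c1ccc(OC)c(-c2c(-c3ccc(OCc4ccccc4)cc3)oc3cc(OC)cc(OC)c3c2=O)c1 | intermediate
15 | 2,4,6-trihydroxyacetophenone | CC(=O)c1c(O)cc(O)cc1O | starting material
16 | 1-[2,4-bis(benzyloxy)-6-hydroxyphenyl]ethan-1-one | CC(=O)c1c(O)cc(OCc2ccccc2)cc1OCc1ccccc1 | intermediate
17 | 2-acetyl-3,5-bis(benzyloxy)phenyl 3-{2-[4-(benzyloxy)phenyl]-5,7-dimethoxy-4-oxo-4H-chromen-3-yl}-4-methoxybenzoate | CC(=O)c1c(OC(=O)c2ccc(OC)c(-c3c(-c4ccc(OCc5ccccc5)cc4)oc4cc(OC)cc(OC)c4c3=O)c2)cc(OCc2ccccc2)cc1OCc1ccccc1 | intermediate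
18 | 1-[2,4-bis(benzyloxy)-6-hydroxyphenyl]-3-(3-{2-[4-(benzyloxy)phenyl]-5,7-dimethoxy-4-oxo-4H-chromen-3-yl}-4-methoxyphenyl)propane-1,3-dione | O=C(CC(=O)c1ccc(OC)c(-c2c(-c3ccc(OCc4ccccc4)cc3)oc3cc(OC)cc(OC)c3c2=O)c1)c1c(O)cc(OCc2ccccc2)cc1OCc1ccccc1 | intermediate
19 | 5,7-bis(benzyloxy)-2-(3-{2-[4-(benzyloxy)phenyl]-5,7-dimethoxy-4-oxo-4H-chromen-3-yl}-4-methoxyphenyl)-4H-chromen-4-one | COc1cc(OC)c2c(=O)c(-c3cc(-c4cc(=O)c5c(OCc6ccccc6)cc(OCc6ccccc6)cc5o4)ccc3OC)c(-c3ccc(OCc4ccccc4)cc3)oc2c1 | intermediate
20 | 5,7-dihydroxy-2-{3-[5-hydroxy-2-(4-hydroxyphenyl)-7-methoxy-4-oxo-4H-chromen-3-yl]-4-methoxyphenyl}-4H-chromen-4-one | COc1cc(O)c2c(=O)c(-c3cc(-c4cc(=O)c5c(O)cc(O)cc5o4)ccc3OC)c(-c3ccc(O)cc3)oc2c1 | target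

## Step count and least certain steps

Total: 11 steps. Longest linear sequence: 8 steps (steps 1, 2, 5, 6, 7, 9, 10, 11 from 1; the branch from 6 through steps 3 and 4 is equally long).

Step 5 (key step). Three things may go wrong:
- The aryl anion may be protonated before it reaches the acyl carbon, which the α-aryl group shields, so the sequence would stop at simple O-arylation.
- The oxa-Michael closure may stay incomplete, because the β-carbon carries an electron-rich aryl group.
- A second aryne may arylate the acidic C3 position of the product.

Fallback, a different construction of ring C by known chemistry, setting out from 1 and 7: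
- Friedel–Crafts C-acylation of 1 with 7 in BF3·OEt2 at 85 °C, ortho to the hydroxyl, should give the deoxybenzoin methyl 3-[2-(2-hydroxy-4,6-dimethoxyphenyl)-2-oxoethyl]-4-methoxybenzoate F1.
- O-Acylation with commercial 4-(benzyloxy)benzoyl chloride (pyridine, DMAP) should give 2-{2-[2-methoxy-5-(methoxycarbonyl)phenyl]acetyl}-3,5-dimethoxyphenyl 4-(benzyloxy)benzoate F2.
- A Baker–Venkataraman shift of the benzylic enolate (LiN(SiMe3)2, THF) and cyclodehydration with TsOH should then give 13 directly.

The route is rejoined at 13, bypassing 5, 9 and 12.

Step 1. Regiocontrol in the bromination may be lost (attack para to the hydroxyl between the two methoxy groups, or double bromination), because all three ring positions are strongly activated.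

Fallback, directed metalation in place of electrophilic substitution, setting out from 1:
- Isopropyl isocyanate with catalytic Et3N should give 3,5-dimethoxyphenyl N-isopropylcarbamate F3.
- N-Silylation in situ (Me3SiOTf, TMEDA), ortho-lithiation between the carbamate and a methoxy group (n-BuLi, TMEDA, −78 °C) and quench with Me3SiCl should give 3,5-dimethoxy-2-(trimethylsilyl)phenyl N-isopropylcarbamate F4.
- Carbamate cleavage with DBU/Et2NH in MeCN and triflation of the phenoxide with PhNTf2 in the same flask should give 5.

The route is rejoined at 5, bypassing 2, 3 and 4.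

Step 6. Hydride abstraction from the hindered 2,3-diaryl system may be slow, or the quinone may instead oxidise the benzylic position of the ring B ether.

Fallback, selenoxide elimination in place of hydride abstraction, setting out from 12:
- The lithium enolate (LiN(SiMe3)2, THF, −78 °C) is trapped with PhSeCl on the face opposite ring B. This should give methyl 3-[(2R,3R)-2-[4-(benzyloxy)phenyl]-5,7-dimethoxy-4-oxo-3-(phenylselanyl)chroman-3-yl]-4-methoxybenzoate F5 (racemic, selenium cis to H-2).
- Oxidation with H2O2 (CH2Cl2, 0 °C to rt) and syn-elimination of the selenoxide towards H-2 should give 13, where the route is rejoined.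

Step 7. Hydroxide may add to C2 of the pyranone and open ring C, with retro-Claisen cleavage of the resulting diketone, in competition with the slow hydrolysis of an electron-rich benzoate.

Fallback, avoiding hydroxide altogether, setting out from 13 and 16: the dilithium dianion of 16 (LiN(SiMe3)2, THF, −78 °C to rt) is acylated directly by the methyl ester of 13 in a crossed Claisen condensation. This should give 18, which rejoins the route at the acid treatment of step 10; 14 and 17 are bypassed, and no compound outside the compound list is made (F0).

Step 11. Chemoselectivity of the ether cleavage may be incomplete: the chelated methyl may be removed only partly, a second methyl ether may be lost, or the electron-rich rings A and D may be C-benzylated by benzyl cations.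

Fallback, separating the two deprotections, setting out from 19:
- Hydrogenolysis (H2, 10% Pd/C, THF/MeOH) should give 5,7-dihydroxy-2-{3-[2-(4-hydroxyphenyl)-5,7-dimethoxy-4-oxo-4H-chromen-3-yl]-4-methoxyphenyl}-4H-chromen-4-one F6.
- Chelation-controlled peri-demethylation with AlCl3 in MeCN at 60 °C should then give 20, where the route is rejoined.

## Further compounds

F1 | step 5 | methyl 3-[2-(2-hydroxy-4,6-dimethoxyphenyl)-2-oxoethyl]-4-methoxybenzoate | COC(=O)c1ccc(OC)c(CC(=O)c2c(O)cc(OC)cc2OC)c1
F2 | step 5 | 2-{2-[2-methoxy-5-(methoxycarbonyl)phenyl]acetyl}-3,5-dimethoxyphenyl 4-(benzyloxy)benzoate | COC(=O)c1ccc(OC)c(CC(=O)c2c(OC(=O)c3ccc(OCc4ccccc4)cc3)cc(OC)cc2OC)c1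
F3 | step 1 | 3,5-dimethoxyphenyl N-isopropylcarbamate | COc1cc(OC)cc(OC(=O)NC(C)C)c1
F4 | step 1 | 3,5-dimethoxy-2-(trimethylsilyl)phenyl N-isopropylcarbamate | COc1cc(OC)c([Si](C)(C)C)c(OC(=O)NC(C)C)c1
F5 | step 6 | methyl 3-[(2R,3R)-2-[4-(benzyloxy)phenyl]-5,7-dimethoxy-4-oxo-3-(phenylselanyl)chroman-3-yl]-4-methoxybenzoate, racemic (2R,3R enantiomer written) | O=C1c2c(OC)cc(OC)cc2O[C@H](c2ccc(OCc3ccccc3)cc2)[C@]1([Se]c1ccccc1)c1cc(C(=O)OC)ccc1OC
F0 | step 7 | none | none
F6 | step 11 | 5,7-dihydroxy-2-{3-[2-(4-hydroxyphenyl)-5,7-dimethoxy-4-oxo-4H-chromen-3-yl]-4-methoxyphenyl}-4H-chromen-4-one | COc1cc(OC)c2c(=O)c(-c3cc(-c4cc(=O)c5c(O)cc(O)cc5o4)ccc3OC)c(-c3ccc(O)cc3)oc2c1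
A1 | alternative 1 | 2-acetyl-3,5-bis(benzyloxy)phenyl 3-(2-{2-(benzyloxy)-6-[4-(benzyloxy)benzoyloxy]-4-methoxyphenyl}-2-oxoethyl)-4-methoxybenzoate | COc1cc(OCc2ccccc2)c(C(=O)Cc2cc(C(=O)Oc3cc(OCc4ccccc4)cc(OCc4ccccc4)c3C(C)=O)ccc2OC)c(OC(=O)c2ccc(OCc3ccccc3)cc2)c1
A2 | alternative 1 | 5,7-bis(benzyloxy)-2-(3-{5-(benzyloxy)-2-[4-(benzyloxy)phenyl]-7-methoxy-4-oxo-4H-chromen-3-yl}-4-methoxyphenyl)-4H-chromen-4-one | COc1cc(OCc2ccccc2)c2c(=O)c(-c3cc(-c4cc(=O)c5c(OCc6ccccc6)cc(OCc6ccccc6)cc5o4)ccc3OC)c(-c3ccc(OCc4ccccc4)cc3)oc2c1
A3 | alternative 2 | 2,4,6-trimethoxybenzoyl chloride | COc1cc(OC)c(C(Cl)=O)c(OC)c1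
A4 | alternative 2 | methyl 3-[(4-isopropoxyphenyl)ethynyl]-4-(tosyloxy)benzoate | COC(=O)c1ccc(OS(=O)(=O)c2ccc(C)cc2)c(C#Cc2ccc(OC(C)C)cc2)c1
A5 | alternative 2 | methyl 3-[2-(4-isopropoxyphenyl)-5,7-dimethoxy-4-oxo-4H-chromen-3-yl]-4-(tosyloxy)benzoate | COc1cc(OC)c2c(=O)c(-c3cc(C(=O)OC)ccc3OS(=O)(=O)c3ccc(C)cc3)c(-c3ccc(OC(C)C)cc3)oc2c1
A6 | alternative 3 | 5-(benzyloxy)-2-[4-(benzyloxy)phenyl]-7-methoxy-3-(methoxyethynyl)-4H-chromen-4-one | COC#Cc1c(-c2ccc(OCc3ccccc3)cc2)oc2cc(OC)cc(OCc3ccccc3)c2c1=O
A7 | alternative 3 | methyl coumalate (methyl 2-oxo-2H-pyran-5-carboxylate) | COC(=O)c1ccc(=O)oc1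
A8 | alternative 3 | methyl 3-{5-(benzyloxy)-2-[4-(benzyloxy)phenyl]-7-methoxy-4-oxo-4H-chromen-3-yl}-4-methoxybenzoate | COC(=O)c1ccc(OC)c(-c2c(-c3ccc(OCc4ccccc4)cc3)oc3cc(OC)cc(OCc4ccccc4)c3c2=O)c1
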